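**Retrosynthetic overview**
1. The side-chain CH2 sits on C-4 of the cyclohexadienone ring, between the two enolised carbonyl carbons C-3 and C-5, so core plus CH2 is a latent 2-methylene-1,3-dione (a 1-oxadiene of o-quinone-methide type). The cyclopentane CH that carries this CH2 (C-1') is α to the carbinol carbon C-2', a latent ketone, so C-1'=C-2' can be a silyl enol ether.
2. Key disconnection: the CH2–C-1' bond, made by inverse-demand hetero-Diels–Alder reaction of the methylene trione with the silyl enol ether of (S)-3-isopropenylcyclopentanone. The temporary dihydropyran ketal ring is opened in the same operation, and the C-2' carbinol follows by methyl addition.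
3. The enol ether comes from cyclopentenone by Rh/BINAP asymmetric 1,4-isopropenylation with O-silyl trapping (sets C-5'). The methylene trione comes from 2-methylphloroglucinol by acylation, dearomatising gem-diprenylation, α-selenenylation and selenoxide elimination.
4. Ring order: the core carbocycle is the dearomatised aromatic ring (step 2), the cyclopentane is bought as cyclopentenone, and the temporary pyran ring is closed and reopened in step 5.

Key step: step 5

Remark: the trione core is written throughout as the enol tautomer of the target SMILES; 6 and 11 are racemic at the selenium-bearing ring carbon, which becomes sp2 in 12; 14 may equilibrate with a cyclic hemiketal and is written as the keto form.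

**Step 1**
Reactants: 1 2-methylphloroglucinol; 2 isovaleryl chloride
Product: 3 3-methyl-1-(2,4,6-trihydroxy-3-methylphenyl)butan-1-one
Conditions: AlCl3 (3.5 equiv), PhNO2/CH2Cl2, 0 → 50 °C; aq. HCl
Reagents that add atoms: none
Why: Friedel–Crafts C-acylation of the highly activated triol; the two free ring positions are equivalent by symmetry and the first acyl group deactivates the ring against a second acylation.

**Step 2**
Reactants: 3 3-methyl-1-(2,4,6-trihydroxy-3-methylphenyl)butan-1-one; 4 prenyl bromide (2.2 equiv)
Product: 5 3,5-dihydroxy-4-methyl-2-(3-methylbutanoyl)-6,6-bis(3-methylbut-2-en-1-yl)cyclohexa-2,4-dien-1-one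
Conditions: NaOMe (3 equiv), MeOH, 0 °C → rt; acidify
Reagents that add atoms: none
Why: Base-mediated dearomatising C-alkylation of the phloroglucinolate, closely precedented for the double prenylation of C-methyl acylphloroglucinols: the first prenyl group enters the only unsubstituted ring carbon and the second, as that precedent indicates, the same carbon, which becomes quaternary and locks the ring as the enolised trione; O-prenyl and methyl/prenyl-quaternary isomers are expected as minor products to be removed by chromatography.

**Step 3**
Reactants: 5 3,5-dihydroxy-4-methyl-2-(3-methylbutanoyl)-6,6-bis(3-methylbut-2-en-1-yl)cyclohexa-2,4-dien-1-one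
Product: 6 3-hydroxy-4-methyl-2-(3-methylbutanoyl)-6,6-bis(3-methylbut-2-en-1-yl)-4-(phenylselanyl)cyclohex-2-ene-1,5-dione (racemic)
Conditions: PhSeCl (1.05 equiv), pyridine (1.2 equiv), CH2Cl2, −20 → 0 °C
Reagents that add atoms: benzeneselenenyl chloride, Cl[Se]c1ccccc1
Why: Electrophilic α-selenenylation of a 2-alkyl-1,3-dione enol: C-4, the ring carbon between the two enolised carbonyls, is the most nucleophilic carbon (the acyl-bearing C-2 is a fully substituted tricarbonyl carbon), and the pyridine-moderated selenium electrophile should leave the prenyl double bonds untouched; the new quaternary centre is racemic and is destroyed in step 5.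

**Step 4**
Reactants: 7 cyclopent-2-en-1-one; 8 isopropenylmagnesium bromide
Product: 10 triethyl{[(3S)-3-(prop-1-en-2-yl)cyclopent-1-en-1-yl]oxy}silane, via titanium enolate 9 (not isolated)
Conditions: 8, ClTi(OiPr)3, THF, −78 → 0 °C; then 7, [Rh(OH)((S)-BINAP)]2 (3 mol % Rh), THF, 20 °C; then LiOiPr, Et3SiCl, 0 °C → rt
Reagents that add atoms: chlorotriethylsilane, CC[Si](Cl)(CC)CC
Why: Rhodium(I)/BINAP-catalysed asymmetric 1,4-addition of an organotitanium triisopropoxide under aprotic conditions (established for aryl groups on 7; alkenyl transfer to Rh–BINAP is established from boron and zirconium): the ligand-controlled carborhodation sets the C-3 stereocentre (expected S with (S)-BINAP by analogy with aryl transfer), and the titanium enolate 9 is silylated on oxygen without proton exchange, so the enol ether double bond lies regiospecifically between C-1 and C-2, towards the isopropenyl-bearing carbon.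

**Step 5**
Reactants: 6 3-hydroxy-4-methyl-2-(3-methylbutanoyl)-6,6-bis(3-methylbut-2-en-1-yl)-4-(phenylselanyl)cyclohex-2-ene-1,5-dione; 10 triethyl{[(3S)-3-(prop-1-en-2-yl)cyclopent-1-en-1-yl]oxy}silane (1.5 equiv)
Product: 14 3,5-dihydroxy-2-(3-methylbutanoyl)-6,6-bis(3-methylbut-2-en-1-yl)-4-{[(1R,2S)-5-oxo-2-(prop-1-en-2-yl)cyclopentyl]methyl}cyclohexa-2,4-dien-1-one, via selenoxide 11 (not isolated), via methylene trione 12 (not isolated), via cycloadduct ketal 13 (not isolated)
Conditions: 6, dimethyldioxirane (1.0 equiv, in acetone), CH2Cl2, −78 °C; then 10, 4 Å MS, −78 → 0 °C; then AcOH/THF/H2O, 0 °C → rt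
Reagents that add atoms: none
Why: Chemoselective Se-oxidation gives selenoxide 11, whose syn-elimination can only take a methyl hydrogen (the other neighbours of the Se-bearing carbon are carbonyl carbons) and so releases the 2-methylene-1,3-dione 12, a 1-oxadiene that combines at low temperature with the electron-rich enol ether double bond of 10 in an inverse-electron-demand hetero-Diels–Alder reaction (or its stepwise Mukaiyama–Michael/ring-closure limit), forming the CH2–C-1' bond and an O–C ketal bond; hydrolysis of the silyl ketal 13 then collapses the temporary ring to the cyclopentanone and the enol. The closest known reaction types are the selenoxide route to 2-alkylidene-1,3-diones and the [4+2] cycloaddition of alkylidene-1,3-diones and o-quinone methides (including those of dearomatised acylphloroglucinols) with enol ethers and alkenes. The only ring closed is the temporary 3,4-dihydro-2H-pyran, formed by [4+2] cycloaddition suprafacially on the enol ether and therefore cis-fused to the cyclopentane, and opened again in the same operation. The new stereocentre C-1' is set by approach of the heterodiene to the enol ether face anti to the neighbouring isopropenyl group on C-5' (trans), and because it is α to the unveiled ketone the same trans isomer is also the thermodynamic one; the ketal carbon is only a transient stereocentre. Regiochemistry (CH2 to the enol ether β-carbon) follows from the polarisation of both partners, either flanking carbonyl of 12 may act as the oxadiene oxygen because both ketals hydrolyse to 14, and chemoselectivity for the enol ether over the prenyl and isopropenyl double bonds rests on its far higher nucleophilicity. Two-electron generation of 12 avoids a ring-centred radical, which would cyclise onto the neighbouring prenyl groups.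

**Step 6**
Reactants: 14 3,5-dihydroxy-2-(3-methylbutanoyl)-6,6-bis(3-methylbut-2-en-1-yl)-4-{[(1R,2S)-5-oxo-2-(prop-1-en-2-yl)cyclopentyl]methyl}cyclohexa-2,4-dien-1-one
Product: 15 3,5-dihydroxy-4-{[(1R,2S,5S)-2-hydroxy-2-methyl-5-(prop-1-en-2-yl)cyclopentyl]methyl}-2-(3-methylbutanoyl)-6,6-bis(3-methylbut-2-en-1-yl)cyclohexa-2,4-dien-1-one
Conditions: MeMgBr (5 equiv), anhydrous CeCl3 (5 equiv), THF, −78 → −20 °C; AcOH quench at −78 °C, pH 5 buffer
Reagents that add atoms: methylmagnesium bromide, C[Mg]Br
Why: Organocerium-type 1,2-addition of methyl to the cyclopentanone (the first two equivalents turn the two acidic enols into enolates, which masks every core carbonyl, and cerium suppresses α-deprotonation): the methyl group should enter anti to the adjacent CH2 substituent on C-1' (1,2-induction, as in hydride and alkyl additions to trans-2,3-disubstituted cyclopentanones), giving OH cis to that CH2 and the (2'S) carbinol.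

**Compound list**
1 | 2-methylbenzene-1,3,5-triol (2-methylphloroglucinol) | Cc1c(O)cc(O)cc1O | starting material
2 | 3-methylbutanoyl chloride (isovaleryl chloride) | CC(C)CC(=O)Cl | starting material
3 | 3-methyl-1-(2,4,6-trihydroxy-3-methylphenyl)butan-1-one | CC(C)CC(=O)c1c(O)cc(O)c(C)c1O | intermediate
4 | 1-bromo-3-methylbut-2-ene (prenyl bromide) | CC(C)=CCBr | starting material
5 | 3,5-dihydroxy-4-methyl-2-(3-methylbutanoyl)-6,6-bis(3-methylbut-2-en-1-yl)cyclohexa-2,4-dien-1-one | CC1=C(O)C(CC=C(C)C)(CC=C(C)C)C(=O)C(C(=O)CC(C)C)=C1O | intermediate
6 | 3-hydroxy-4-methyl-2-(3-methylbutanoyl)-6,6-bis(3-methylbut-2-en-1-yl)-4-(phenylselanyl)cyclohex-2-ene-1,5-dione (racemic) | CC1([Se]c2ccccc2)C(=O)C(CC=C(C)C)(CC=C(C)C)C(=O)C(C(=O)CC(C)C)=C1O | intermediate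
7 | cyclopent-2-en-1-one | O=C1C=CCC1 | starting material
8 | prop-1-en-2-ylmagnesium bromide (isopropenylmagnesium bromide) | C=C(C)[Mg]Br | starting material
9 | tri(propan-2-yloxy){[(3S)-3-(prop-1-en-2-yl)cyclopent-1-en-1-yl]oxy}titanium (titanium enolate) | C=C(C)[C@H]1CCC(O[Ti](OC(C)C)(OC(C)C)OC(C)C)=C1 | intermediate (not isolated)
10 | triethyl{[(3S)-3-(prop-1-en-2-yl)cyclopent-1-en-1-yl]oxy}silane | C=C(C)[C@H]1CCC(O[Si](CC)(CC)CC)=C1 | intermediate
11 | 4-(benzeneseleninyl)-3-hydroxy-4-methyl-2-(3-methylbutanoyl)-6,6-bis(3-methylbut-2-en-1-yl)cyclohex-2-ene-1,5-dione (selenoxide of 6) | CC1([Se](=O)c2ccccc2)C(=O)C(CC=C(C)C)(CC=C(C)C)C(=O)C(C(=O)CC(C)C)=C1O | intermediate (not isolated)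
12 | 3-hydroxy-4-methylidene-2-(3-methylbutanoyl)-6,6-bis(3-methylbut-2-en-1-yl)cyclohex-2-ene-1,5-dione (methylene trione) | C=C1C(=O)C(CC=C(C)C)(CC=C(C)C)C(=O)C(C(=O)CC(C)C)=C1O | intermediate (not isolated)
13 | hetero-Diels–Alder adduct: dihydropyran cis-fused to the cyclopentane, OSiEt3 on the ring-fusion ketal carbon, pyran oxygen and ring-fusion CH2 cis, isopropenyl trans to that CH2; core ring carries OH, 3-methylbutanoyl, C=O and the gem-diprenyl carbon | C=C(C)[C@H]1CC[C@]2(O[Si](CC)(CC)CC)OC3=C(C[C@H]12)C(O)=C(C(=O)CC(C)C)C(=O)C3(CC=C(C)C)CC=C(C)C | intermediate (not isolated)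
14 | 3,5-dihydroxy-2-(3-methylbutanoyl)-6,6-bis(3-methylbut-2-en-1-yl)-4-{[(1R,2S)-5-oxo-2-(prop-1-en-2-yl)cyclopentyl]methyl}cyclohexa-2,4-dien-1-one | C=C(C)[C@H]1CCC(=O)[C@@H]1CC1=C(O)C(CC=C(C)C)(CC=C(C)C)C(=O)C(C(=O)CC(C)C)=C1O | intermediate
15 | 3,5-dihydroxy-4-{[(1R,2S,5S)-2-hydroxy-2-methyl-5-(prop-1-en-2-yl)cyclopentyl]methyl}-2-(3-methylbutanoyl)-6,6-bis(3-methylbut-2-en-1-yl)cyclohexa-2,4-dien-1-one (CNP0332156.1) | C=C(C)[C@H]1CC[C@](C)(O)[C@@H]1CC1=C(O)C(CC=C(C)C)(CC=C(C)C)C(=O)C(C(=O)CC(C)C)=C1O | target

**Step count and risks**
Total steps: 6. Longest linear sequence: 5 steps (1 → 2 → 3 → 5 → 6); step 4 is the convergent branch.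

Step 5 (most at risk). The methylene trione may be lost to self-dimerisation or to an intramolecular ene/cycloaddition with a neighbouring prenyl group, or the silyl enol ether may be destroyed by selenium by-products or by the acidic enol before it cycloadds. The fallback sets out from 6 and separates the oxidation from the C–C bond formation. Compound 6 is oxidised with dimethyldioxirane at −78 °C in the presence of morpholine (3 equiv). The amine adds to 12 as it forms and also intercepts the selenenic acid, giving the morpholine Mannich base F1, which is purified free of selenium. F1 and 10 (2 equiv) are then heated in toluene at 80–90 °C. Slow retro-Mannich loss of morpholine, the known thermal release of methylene diones and o-quinone methides from Mannich bases, regenerates 12 at low stationary concentration under oxidant-free conditions. Cycloaddition with 10 returns to the route at 13, which is hydrolysed to 14 as in step 5.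

Step 4. Transfer of the α-branched alkenyl group from titanium to rhodium may be slow, with erosion of enantioselectivity or competing 1,2-addition. The fallback sets out from 7 and 8 and separates regiocontrol from enantiocontrol. Copper-catalysed conjugate addition of 8 to 7 with in situ silylation (CuBr·SMe2 cat., Et3SiCl, THF, −78 °C) gives the racemic silyl enol ether F2 regiospecifically. Step 5 run on F2 gives the racemic cycloadduct F3 and, after hydrolysis, the racemic trans-ketone F4. F4 is resolved by crystallisation of the diastereomeric cinchonidine salts of its acidic enol, or by chromatography on a chiral stationary phase. The (1R,2S)-enantiomer is 14, where the route is rejoined.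

Step 6. The basic methyl reagent may deprotonate α to the ketone instead of adding, or the two carbonyl faces may be poorly discriminated. The fallback sets out from 14 and replaces the carbanion addition by methylene transfer followed by hydride opening. Corey–Chaykovsky reaction with dimethylsulfonium methylide (Me3S+ I−, KHMDS, excess to cover the two enols, THF/DMSO, −10 °C) adds irreversibly from the face anti to the C-1' substituent and gives the spiro-epoxide F5, with the epoxide oxygen cis to the CH2–core group. Regioselective opening at the epoxide CH2 with LiEt3BH (THF, 0 °C) gives the tertiary alcohol and returns to the route at 15.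

**Further compounds**
F1 | step 5 | 3,5-dihydroxy-2-(3-methylbutanoyl)-6,6-bis(3-methylbut-2-en-1-yl)-4-(morpholin-4-ylmethyl)cyclohexa-2,4-dien-1-one (Mannich base) | CC(C)CC(=O)C1=C(O)C(CN2CCOCC2)=C(O)C(CC=C(C)C)(CC=C(C)C)C1=O
F2 | step 4 | racemic triethyl{[3-(prop-1-en-2-yl)cyclopent-1-en-1-yl]oxy}silane | C=C(C)C1CCC(O[Si](CC)(CC)CC)=C1
F3 | step 4 | racemic cycloadduct (13 together with its mirror image; SMILES of the mirror image) | C=C(C)[C@@H]1CC[C@@]2(O[Si](CC)(CC)CC)OC3=C(C[C@@H]12)C(O)=C(C(=O)CC(C)C)C(=O)C3(CC=C(C)C)CC=C(C)C
F4 | step 4 | racemic trans-ketone (14 together with its mirror image; SMILES of the mirror image) | C=C(C)[C@@H]1CCC(=O)[C@H]1CC1=C(O)C(CC=C(C)C)(CC=C(C)C)C(=O)C(C(=O)CC(C)C)=C1O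
F5 | step 6 | spiro-epoxide of 14 at the cyclopentanone carbon, epoxide oxygen cis to the CH2–core substituent | C=C(C)[C@H]1CC[C@@]2(CO2)[C@@H]1CC1=C(O)C(CC=C(C)C)(CC=C(C)C)C(=O)C(C(=O)CC(C)C)=C1O
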